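**Retrosynthetic overview**

1. Ring letters: A = benzo ring of the chromane, B = 4-hydroxyphenyl on C2, C = pyran ring (O1, C2, C3, C4, C4a, C8a), D = acylphloroglucinol on C4. Target 16 ⇐ hydrogenolysis of pentabenzyl ether 15 ⇐ C-acylation of ring D (aryl bromide 9 → aryllithium + Weinreb amide 12).
2. 9 ⇐ catalytic asymmetric oxa-[4+2] cycloaddition of o-quinone methide 8 (heterodiene O1=C8a–C4a=C4, from benzhydrol 6) with styrene 7 (C3=C2). This disconnects C4–C3 and O1–C2 and both stereocentres.
3. 6 ⇐ aldehyde 3 + aryllithium 4, from dibromide 2 ⇐ triether 1.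
4. Ring order: rings A, B and D are bought as arenes; ring C is the only ring built and is closed last, in step 3.
5. Enabling feature: in ring A the oxygen O1 on C8a sits ortho, and the C7 oxygen para, to C4a, which carries C4 between the electron-rich rings A and D. O1–C8a–C4a–C4 is therefore a latent o-quinone methide, and C2–C3 with the p-oxygenated ring B is a latent electron-rich styrene.

Key step: step 3

**Remarks on the chemistry (assumptions)**

- The sense of induction of the chiral N-triflylphosphoramide is assumed; should the (R)-catalyst deliver the (2S,4S) adduct, the (S)-catalyst is used instead.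
- Compound 1 is taken as commercial; otherwise it should be available from phloroglucinol via its triacetate and benzyl chloride.

**Route**

Step 1
Reactants: 1 1,3,5-tris(benzyloxy)benzene
Product: 2 1,3,5-tris(benzyloxy)-2,4-dibromobenzene
Conditions: NBS (2.05 equiv), CH2Cl2, −40 °C → 0 °C
Reagents that add atoms: N-bromosuccinimide, O=C1CCC(=O)N1Br
Why: Electrophilic aromatic bromination of the strongly activated triether, in which the three free positions of 1 and then the two of the monobromide are equivalent, so that two equivalents of NBS should give a single dibromide.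

Step 2
Reactants: 2 1,3,5-tris(benzyloxy)-2,4-dibromobenzene; 3 4-(benzyloxy)-2-hydroxybenzaldehyde
Product: 6 [4-(benzyloxy)-2-hydroxyphenyl][2,4,6-tris(benzyloxy)-3-bromophenyl]methanol (racemic), via aryllithium 4 (not isolated), via sodium phenoxide 5 (not isolated)
Conditions: 2, n-BuLi (1.0 equiv), THF, −78 °C; then 5 [from 3, NaH (1.05 equiv), THF, 0 °C], −78 °C → −20 °C; sat. aq NH4Cl; chromatography on Et3N-deactivated silica
Reagents that add atoms: none
Why: Bromine–lithium exchange at one of the two equivalent C–Br bonds followed by 1,2-addition of the aryllithium to the aldehyde, whose phenol is masked as its sodium salt; the carbinol centre is formed racemic on purpose because it is erased in step 3.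

Step 3
Reactants: 6 [4-(benzyloxy)-2-hydroxyphenyl][2,4,6-tris(benzyloxy)-3-bromophenyl]methanol; 7 1-(benzyloxy)-4-ethenylbenzene
Product: 9 (2R,4R)-7-(benzyloxy)-2-[4-(benzyloxy)phenyl]-4-[2,4,6-tris(benzyloxy)-3-bromophenyl]chromane, via o-quinone methide 8 (not isolated)
Conditions: 7 (3 equiv), (R)-3,3'-bis(2,4,6-triisopropylphenyl)-1,1'-binaphthyl-2,2'-diyl N-triflylphosphoramide (10 mol %), 4 Å MS, toluene, −20 °C → rt
Reagents that add atoms: none
Why: The strong chiral acid ionises 6 (loss of water; the cation lies between the electron-rich rings A and D) to the (E)-o-quinone methide 8, held as a hydrogen-bonded ion pair with the phosphoramide, the CH2 terminus of 7 then attacks C4 and the p-benzyloxybenzylic cation developing at C2 is captured by O1 in an asynchronous inverse-electron-demand oxa-Diels–Alder reaction. The closest known reaction type is the chiral Brønsted acid (N-triflylphosphoramide) catalysed [4+2] cycloaddition of o-quinone methides, generated from o-hydroxybenzhydryl alcohols, with styrenes to give cis-2,4-diarylchromanes. Ring C is closed by an intermolecular [4+2] annulation, four atoms (O1, C8a, C4a, C4) from 8 and two (C3, C2) from 7, with C4–C3 formed ahead of O1–C2. C4 is set by the catalyst, whose 3,3'-aryl walls shield one face of the methide carbon within the ion pair (absolute control). C2 is set relative to C4 by the endo, chair-like transition state that places rings B and D both pseudo-equatorial (2,4-cis), and since the cis isomer is also the thermodynamic one, any reversible O1–C2 ionisation under the acid can only correct C2 and cannot touch C4. The step needs site selectivity of quinone methide formation and regioselectivity of the alkene: the first is secured because only ring A keeps a free ortho-OH (all three oxygens of ring D are benzylated, so ring C cannot fuse to ring D), the second by the polarity match of the styrene CH2 with C4 and by the para oxygen of ring B, which stabilises positive charge at C2.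

Step 4
Reactants: 10 dodecanoyl chloride; 11 N,O-dimethylhydroxylamine hydrochloride
Product: 12 N-methoxy-N-methyldodecanamide
Conditions: Et3N (2.2 equiv), CH2Cl2, 0 °C → rt
Reagents that add atoms: none
Why: Nucleophilic acyl substitution of the acid chloride by the hydroxylamine liberated with Et3N (Weinreb amide formation).

Step 5
Reactants: 9 (2R,4R)-7-(benzyloxy)-2-[4-(benzyloxy)phenyl]-4-[2,4,6-tris(benzyloxy)-3-bromophenyl]chromane; 12 N-methoxy-N-methyldodecanamide
Product: 15 1-{2,4,6-tris(benzyloxy)-3-[(2R,4R)-7-(benzyloxy)-2-[4-(benzyloxy)phenyl]chroman-4-yl]phenyl}dodecan-1-one, via aryllithium 13 (not isolated), via lithium hemiaminal alkoxide 14 (not isolated)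
Conditions: n-BuLi (1.1 equiv), THF, −78 °C, 15 min; then 12 (1.5 equiv), −78 °C → 0 °C; sat. aq NH4Cl
Reagents that add atoms: none
Why: Bromine–lithium exchange should outrun any deprotonation at −78 °C and the aryllithium adds once to the Weinreb amide, the chelated tetrahedral adduct releasing the ketone only on work-up (Weinreb ketone synthesis), so that C2 and C4 are not touched.

Step 6
Reactants: 15 1-{2,4,6-tris(benzyloxy)-3-[(2R,4R)-7-(benzyloxy)-2-[4-(benzyloxy)phenyl]chroman-4-yl]phenyl}dodecan-1-one
Product: 16 1-{2,4,6-trihydroxy-3-[(2R,4R)-7-hydroxy-2-(4-hydroxyphenyl)chroman-4-yl]phenyl}dodecan-1-one (target)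
Conditions: H2 (1 atm), Pd(OH)2 on carbon (20 wt %), THF/MeOH 1:1, rt
Reagents that add atoms: none
Why: Hydrogenolysis of the five aryl benzyl ethers under neutral conditions, a standard last step for benzyl-protected flavans and acylphloroglucinols, should leave the chelated aryl ketone, the O1–C2 bond and both stereocentres intact if stopped at full debenzylation.

**Compound list**

1 | 1,3,5-tris(benzyloxy)benzene | c1c(OCc2ccccc2)cc(OCc2ccccc2)cc1OCc1ccccc1 | starting material
2 | 1,3,5-tris(benzyloxy)-2,4-dibromobenzene | Brc1c(OCc2ccccc2)cc(OCc2ccccc2)c(Br)c1OCc1ccccc1 | intermediate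
3 | 4-(benzyloxy)-2-hydroxybenzaldehyde | O=Cc1ccc(OCc2ccccc2)cc1O | starting material
4 | [2,4,6-tris(benzyloxy)-3-bromophenyl]lithium | [Li]c1c(OCc2ccccc2)cc(OCc2ccccc2)c(Br)c1OCc1ccccc1 | intermediate (not isolated)
5 | sodium 5-(benzyloxy)-2-formylphenolate | O=Cc1ccc(OCc2ccccc2)cc1[O-].[Na+] | intermediate (not isolated)
6 | [4-(benzyloxy)-2-hydroxyphenyl][2,4,6-tris(benzyloxy)-3-bromophenyl]methanol (racemic) | OC(c1ccc(OCc2ccccc2)cc1O)c1c(OCc2ccccc2)cc(OCc2ccccc2)c(Br)c1OCc1ccccc1 | intermediate
7 | 1-(benzyloxy)-4-ethenylbenzene (4-benzyloxystyrene) | C=Cc1ccc(OCc2ccccc2)cc1 | starting material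
8 | (E)-3-(benzyloxy)-6-{[2,4,6-tris(benzyloxy)-3-bromophenyl]methylidene}cyclohexa-2,4-dien-1-one | O=C1C=C(OCc2ccccc2)C=C/C1=C\c1c(OCc2ccccc2)cc(OCc2ccccc2)c(Br)c1OCc1ccccc1 | intermediate (not isolated)
9 | (2R,4R)-7-(benzyloxy)-2-[4-(benzyloxy)phenyl]-4-[2,4,6-tris(benzyloxy)-3-bromophenyl]chromane | Brc1c(OCc2ccccc2)cc(OCc2ccccc2)c([C@@H]2C[C@H](c3ccc(OCc4ccccc4)cc3)Oc3cc(OCc4ccccc4)ccc32)c1OCc1ccccc1 | intermediate
10 | dodecanoyl chloride | CCCCCCCCCCCC(=O)Cl | starting material
11 | N,O-dimethylhydroxylamine hydrochloride | CNOC.Cl | starting material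
12 | N-methoxy-N-methyldodecanamide | CCCCCCCCCCCC(=O)N(C)OC | intermediate
13 | {2,4,6-tris(benzyloxy)-3-[(2R,4R)-7-(benzyloxy)-2-[4-(benzyloxy)phenyl]chroman-4-yl]phenyl}lithium | [Li]c1c(OCc2ccccc2)cc(OCc2ccccc2)c([C@@H]2C[C@H](c3ccc(OCc4ccccc4)cc3)Oc3cc(OCc4ccccc4)ccc32)c1OCc1ccccc1 | intermediate (not isolated)
14 | lithium 1-{2,4,6-tris(benzyloxy)-3-[(2R,4R)-7-(benzyloxy)-2-[4-(benzyloxy)phenyl]chroman-4-yl]phenyl}-1-[methoxy(methyl)amino]dodecan-1-olate (both configurations at C1) | CCCCCCCCCCCC(O[Li])(N(C)OC)c1c(OCc2ccccc2)cc(OCc2ccccc2)c([C@@H]2C[C@H](c3ccc(OCc4ccccc4)cc3)Oc3cc(OCc4ccccc4)ccc32)c1OCc1ccccc1 | intermediate (not isolated)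
15 | 1-{2,4,6-tris(benzyloxy)-3-[(2R,4R)-7-(benzyloxy)-2-[4-(benzyloxy)phenyl]chroman-4-yl]phenyl}dodecan-1-one | CCCCCCCCCCCC(=O)c1c(OCc2ccccc2)cc(OCc2ccccc2)c([C@@H]2C[C@H](c3ccc(OCc4ccccc4)cc3)Oc3cc(OCc4ccccc4)ccc32)c1OCc1ccccc1 | intermediate
16 | 1-{2,4,6-trihydroxy-3-[(2R,4R)-7-hydroxy-2-(4-hydroxyphenyl)chroman-4-yl]phenyl}dodecan-1-one (2,4-cis) | CCCCCCCCCCCC(=O)c1c(O)cc(O)c([C@@H]2C[C@H](c3ccc(O)cc3)Oc3cc(O)ccc32)c1O | target

**Step count**

Total steps: 6. Longest linear sequence: 5 (steps 1, 2, 3, 5, 6); step 4 is a one-step side branch.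

**Steps most likely to fail**

1. Step 3. Facial selectivity at the methide carbon may be poor, because the di-ortho-substituted ring D is twisted out of the quinone methide plane and may fit badly into the catalyst pocket; acid-induced oligomerisation of the styrene may also compete. The fallback sets out from 6 and 7 and replaces catalyst control by resolution. The cycloaddition would be run with an achiral acid (diphenyl phosphate, 10 mol %, toluene, rt), which should still give only the cis adduct, now as the racemate: 9 together with its mirror image (2S,4S)-7-(benzyloxy)-2-[4-(benzyloxy)phenyl]-4-[2,4,6-tris(benzyloxy)-3-bromophenyl]chromane F1. The enantiomers would be separated by preparative HPLC on a polysaccharide chiral stationary phase, and the route is rejoined at 9.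

2. Step 5. Proton transfer from the α-CH2 group of the Weinreb amide to the hindered aryllithium, or slow addition at a carbon flanked by two benzyloxy groups, may lead to protodebromination instead of acylation. The fallback sets out from 9 and changes acyl substitution into addition followed by oxidation. After the same bromine–lithium exchange (n-BuLi, THF, −78 °C) the aryllithium would be trapped with dodecanal, a smaller and more electrophilic partner, to give 1-{2,4,6-tris(benzyloxy)-3-[(2R,4R)-7-(benzyloxy)-2-[4-(benzyloxy)phenyl]chroman-4-yl]phenyl}dodecan-1-ol F2 as a mixture of carbinol epimers. Oxidation with Dess–Martin periodinane (NaHCO3, CH2Cl2, rt) removes this extra centre, and the route is rejoined at 15.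

3. Step 2. Addition of the hindered aryllithium to the phenoxide-deactivated, poorly soluble aldehyde salt may be sluggish, the aryllithium may decay on warming by proton transfer from a benzylic OCH2 group, and the benzhydrol may ionise during isolation. The fallback sets out from 3 and masks the phenol covalently instead of as a salt. O-Allylation (allyl bromide, K2CO3, DMF, rt) would give 2-(allyloxy)-4-(benzyloxy)benzaldehyde F3, a fully soluble and more electrophilic aldehyde. Addition of aryllithium 4 (from 2, as in step 2) at −78 °C should give [2-(allyloxy)-4-(benzyloxy)phenyl][2,4,6-tris(benzyloxy)-3-bromophenyl]methanol F4. The allyl group would be removed under neutral conditions with Pd(PPh3)4 (zerovalent palladium, 3 mol %) and morpholine in THF at rt, and the route is rejoined at 6.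

**Further compounds**

F1 | step 3 | (2S,4S)-7-(benzyloxy)-2-[4-(benzyloxy)phenyl]-4-[2,4,6-tris(benzyloxy)-3-bromophenyl]chromane | Brc1c(OCc2ccccc2)cc(OCc2ccccc2)c([C@H]2C[C@@H](c3ccc(OCc4ccccc4)cc3)Oc3cc(OCc4ccccc4)ccc32)c1OCc1ccccc1
F2 | step 5 | 1-{2,4,6-tris(benzyloxy)-3-[(2R,4R)-7-(benzyloxy)-2-[4-(benzyloxy)phenyl]chroman-4-yl]phenyl}dodecan-1-ol (carbinol epimers) | CCCCCCCCCCCC(O)c1c(OCc2ccccc2)cc(OCc2ccccc2)c([C@@H]2C[C@H](c3ccc(OCc4ccccc4)cc3)Oc3cc(OCc4ccccc4)ccc32)c1OCc1ccccc1
F3 | step 2 | 2-(allyloxy)-4-(benzyloxy)benzaldehyde | C=CCOc1cc(OCc2ccccc2)ccc1C=O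
F4 | step 2 | [2-(allyloxy)-4-(benzyloxy)phenyl][2,4,6-tris(benzyloxy)-3-bromophenyl]methanol (racemic) | OC(c1ccc(OCc2ccccc2)cc1OCC=C)c1c(OCc2ccccc2)cc(OCc2ccccc2)c(Br)c1OCc1ccccc1
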